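At 4.00 h, late in the north run, the target stood at 34.0%, and the meeting asked what such an end point can carry over to two new flasks.

| flask | starting material | free catalyst | remark | time |
|---|---|---|---|---|
| south-west | 14 mM (fed, over 25 min) | 0.2 mol% | run made earlier; the fed solution adds 1.0 times the starting volume |  |
| west | 25 mM (fed, over 25 min) | 0.2 mol% | run made earlier; the fed solution adds 1.0 times the starting volume |  |
| north | 31 mM (fed, over 25 min) | 0.22 mol% | run made earlier; the fed solution adds 1.0 times the starting volume |  |
| winter | 31 mM (fed, over 25 min) | 0.2 mol% | the fed solution adds 1.0 times the starting volume | 4.0 h |
| dawn | 20 mM | 0.3 mol% | everything together at the start, the whole solution of starting material included, so that from the start the volume is larger by 1.0 times the starting volume | 4.0 h |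

- south-west (time / h: target / %): 1.00: 6.9; 2.00: 11.5; 3.00: 14.0; 4.00: 17.7
- west (time / h: target / %): 0.500: 4.7; 1.33: 11.5; 2.50: 20.4; 4.00: 28.8
- north (time / h: target / %): 0.333: 2.3; 0.667: 6.2; 1.50: 19.4; 4.00: 34.0

(each reading ± 1 percentage point)

- charges are per starting volume, the dose included; the dosed solution carries all of it
- where the amount of starting material changes, what is given in equivalents or mol% on it follows
- percentages count the whole charge, also what has not yet gone in

- the winner by amount of target, in percent of the starting material charged; "neither" if no more than 2 percentage points parts them (winter / dawn / neither)
- how much target is there at the end, in percent of the starting material charged: winter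
- how much target is there at the end, in percent of the starting material charged: dawn

The kineticist said at the board that if target forms at a rate proportional to c(starting material) and c(free catalyst), and c(free catalyst) is treated as steady (pseudo-first-order), the rate integrates in closed form: the logarithm of the fraction not yet turned into target falls linearly with time, with an apparent half-life τ. She expected τ to shorten as the dose D grows, D being the charged c(starting material) times the loading, so the product τ·D should carry from run to run.

The process chemist objected that a fed flask has its charge for less time than the clock shows. The average portion enters 12.5 min late, which is half the feed, so he proposed subtracting that from the time of fed runs and from no other.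

I, taking the minutes, reckoned the product on that clock from the last readings, which gave 0.431 mM·h for north and 0.387 mM·h for west, the two doses around winter's. Their mean is the dose-time product K, 0.409 mM·h, a value read from two readings that each scatter by 1 percentage point.

Winter has a dose of 0.0620 mM and the shortened clock. Dawn has a smaller dose, 0.0600 mM, but the full 4.0 h. My reckoning therefore gives 32.9% for winter and 33.4% for dawn. That gap of 0.50 points is smaller than the margin of 2 points, so I committed to neither.

The forecast differs on the winner, naming dawn with 32% for winter and 35% for dawn: “The margin is small, but it favours dawn”.

The flasks give neither, with 33.4% for winter and 34.0% for dawn.

    starting material + free catalyst → free catalyst + target (k = 84.0 L mol⁻¹ min⁻¹)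
    2 free catalyst → spent catalyst (k = 30.0 L mol⁻¹ min⁻¹)
    starting material → side product (k = 0.00150 min⁻¹)

Taken back through the same clocks, winter's yield gives K as 0.401 mM·h and dawn's gives 0.400 mM·h, beside the 0.409 mM·h read from north and west. In dawn, the step to target uses starting material 1.7 times as fast as the step to side product at the start, and that ratio has fallen to 1.2 at 4.00 h, when the flask holds 34.0% target and 23.8% side product, with 42% of the starting material left.

All runs were generated by integration for an exercise; noise was put on by code.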